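**Numbering used throughout**

Compounds: 1 3-(3,4-dimethoxyphenyl)propan-1-ol; 2 its ring bromide; 3 the bromo aldehyde; 4 2,3-dimethoxy-1,4-benzoquinone; 5 enamine of 3; 6 open-chain hydroquinone aldehyde; 7 lactol; 8 hydroquinone alcohol; 9 bis(benzyl ether); 10 protected chroman; 11 hydroquinone; 12 target.

Atoms: chroman O1, C2, C3, C4, C4a, C5–C8, C8a (ring A = C4a, C5–C8, C8a); ring B C1'–C6', with C1' bonded to C3.

## Analysis of the target

Target 12 is an isoflavan quinone: ring A carries methoxy groups at C6 and C7 and is fused to a saturated pyran ring (O1, C2, C3, C4, C4a, C8a). C3 of that ring is bonded to C1' of ring B, a 1,4-benzoquinone with carbonyls at C2' and C5', methoxy groups at C3' and C4' and hydrogen at C6'. C3 is the only stereocentre and is S (C2 > C1' > C4 > H); no other stereocentre can relay to it, so a catalyst has to set it between two methylene neighbours that differ only one atom further out. The quinone is the sensitive part: it is an oxidant and a Michael acceptor, and C3–H is γ to the C5' carbonyl through C1'=C6', so base can remove it via a quinone methide tautomer and erase the stereocentre. Ring A is a 1,2,4-trioxygenated benzene that strong one-electron oxidants would also convert to a quinone, so ring B cannot be unveiled by a harsh oxidative demethylation. The difficulty is therefore threefold: an isolated benzylic stereocentre, a fully oxygenated ring B, and a quinone that must appear last and under neutral conditions. The plan rests on one feature: C1' is, in the parent quinone 4, one of two equivalent unsubstituted CH positions, so ring B can enter with all four oxygens in place by attack of a nucleophilic carbon that becomes C3.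

## Retrosynthetic reasoning

12 ⇒ 11 ⇒ 10. No skeletal bond is cut. The C2' and C5' carbonyls are traced to hydroquinone 11 and then to its bis(benzyl ether) 10. Benzyl is chosen because hydrogenolysis removes it without touching the methyl ethers, and the free hydroquinone 11 can then be oxidised under mild neutral conditions that leave ring A alone. Placing the quinone at the very end keeps the vinylogously acidic C3–H away from every basic step.

10 ⇒ 9. The aryl ether bond O1–C8a is cut, giving a primary alcohol at C2 and a bromide at C8a. Cutting O1–C2 instead would demand a phenol on ring A and an activated C2; cutting C4–C4a would demand a C–H functionalisation. The O1–C8a cut is preferred because the bromide can be put on ring A in the first step by the natural directing effect of the methoxy groups, and because the alcohol is the reduced form of the aldehyde that the key step needs. The forward reaction must form a six-membered aryl alkyl ether from an electron-rich aryl bromide without disturbing C3.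

9 ⇒ 8 ⇒ 7. The benzyl ethers are removed to give hydroquinone alcohol 8, and the C2 alcohol and the C2' hydroxyl of 8 are tied together as the lactol of 7. In the forward direction reduction opens the lactol; from then on C3 is no longer α to a carbonyl equivalent and is configurationally safe. The two phenols are then capped so that only the aliphatic oxygen can take part in the ether closure.

7 ⇒ 3 + 4 (through 5 and 6). The C3–C1' bond is cut, together with the temporary lactol C–O bond. This is the only cut that delivers ring B complete: C1' of 4 is an electrophilic CH, and the carbon α to the aldehyde of 3 is nucleophilic as its enamine 5. The same event creates the stereocentre under catalyst control. Because 4 has a mirror plane, its two free ring carbons are equivalent and no regiochemical question arises. The forward reaction must achieve face-selective C–C bond formation, aromatisation to 6, and ring closure to 7 before the α-aryl aldehyde can enolise.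

3 ⇒ 2 ⇒ 1. Only functional groups change: the aldehyde comes from the primary alcohol 2, and the ring bromide of 2 from electrophilic bromination of commercial 1. The precursor of the key step is thus two routine steps from a catalogue compound.

## Alternatives that were turned down

Alternative 1: Catellani annulation.
- Disconnection: C4–C4a and O1–C8a are cut together, which reduces ring A to 4-iodo-1,2-dimethoxybenzene A2 and the rest of the molecule to the enantiopure bromo alcohol (2S)-2-[3-(benzyloxy)-4,5-dimethoxyphenyl]-3-bromopropan-1-ol A3.
- Forward key step: with Pd(OAc)2, a triarylphosphine, a strained bicyclic olefin as transient mediator and Cs2CO3, A2 adds to zerovalent palladium and the free ortho C–H is palladated. The primary bromide of A3 adds to the palladacycle (tetravalent palladium) and reductive elimination forms C4–C4a. After loss of the mediator the arylpalladium alkoxide closes O1–C8a. The product is (3S)-3-[3-(benzyloxy)-4,5-dimethoxyphenyl]-6,7-dimethoxychroman A1. Hydrogenolysis of A1 and para-oxidation of the freed C5' phenol would follow.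
- For: two bonds and the pyran ring form in one step from a C–H bond, and ring A needs no more than an iodide. On ring-forming economy this is stronger than the chosen route, which needs a separate CuI-mediated closure and a lactol that is opened again.
- Against: A2 has no ortho substituent, so after the first alkylation a second ortho palladation at the other free position competes with expulsion of the mediator. Termination by an aliphatic alkoxide is the least favourable ipso step. A3 has a benzylic hydrogen β to bromide and a γ-hydroxyl, so under hot Cs2CO3 it can eliminate (destroying the stereocentre) or close to an oxetane. The key step creates no stereocentre, so A3 must be made enantiopure by separate asymmetric chemistry. Ring B of A1 is one oxygen short (C2'), so a late phenol-to-quinone oxidation remains.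
- Comparison: the chosen strategy sets C3 in the bond-forming step, has no ambiguous C–H site, and brings ring B in fully oxygenated.

Alternative 2: three-component conjunctive coupling.
- Disconnection: C3–C1' and C4–C4a are cut across a vinyl unit, giving [3,4-dimethoxy-2-(methoxymethoxy)phenyl]lithium A7, vinylboronic acid pinacol ester A5 and 2-(benzyloxy)-4,5-dimethoxyphenyl trifluoromethanesulfonate A6.
- Forward key step: A7 and A5 form a boron ate complex. The arylpalladium species formed from A6 with Pd(OAc)2 and a Mandyphos ligand binds the vinyl group and triggers 1,2-migration of the ring B aryl from boron to the α-carbon while ring A is delivered to the β-carbon. The product is 2-{(1S)-2-[2-(benzyloxy)-4,5-dimethoxyphenyl]-1-[3,4-dimethoxy-2-(methoxymethoxy)phenyl]ethyl}-4,4,5,5-tetramethyl-1,3,2-dioxaborolane A4.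
- For: both C–C bonds at C3 and the stereocentre form in one catalytic enantioselective event from three simple pieces. In convergence this is stronger than the chosen route, and the C–B bond of A4 can be elaborated with retention.
- Against: the migrating aryl of A7 carries an ortho acetal oxygen and A6 an ortho benzyloxy group on an electron-rich ring, so migration is hindered and oxidative addition slow, which opens the way to direct aryl transfer. C2 is absent from A4 and must be inserted by a Matteson homologation on a hindered benzylic boronate and then oxidised. Ring A debenzylation, Mitsunobu closure of O1–C2, acetal removal and para-oxidation at C5' follow, five to six steps in all.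
- Comparison: the chosen strategy needs no carbon insertion and no late C–H oxygenation, because the quinone supplies ring B in its final oxygen pattern.

Alternative 3: aminocatalytic ortho-quinone methide annulation.
- Disconnection: C3–C4 and O1–C2 are cut, giving 2-[2-(benzyloxy)-3,4-dimethoxyphenyl]acetaldehyde A9 and 4,5-dimethoxy-2-[(4-methylbenzenesulfonyl)methyl]phenol A10, the latter as precursor of the ortho-quinone methide.
- Forward key step: a diarylprolinol silyl ether converts A9 to its enamine, whose carbon attacks the exocyclic methylene of the quinone methide released from A10 by mild base. The phenol oxygen then closes on the aldehyde carbon. The product is (3S)-3-[2-(benzyloxy)-3,4-dimethoxyphenyl]-6,7-dimethoxychroman-2-ol A8, a mixture at C2. Ionic reduction of the lactol A8, hydrogenolysis and para-oxidation of the C2' phenol would finish the synthesis.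
- For: the pyran ring and the stereocentre are made in one organocatalytic step, with no aryl halide and no metal-mediated etherification. On ring construction and on the length of the finishing sequence this is as strong as or stronger than the chosen route.
- Against: A9 is an arylacetaldehyde, prone to self-condensation and oxidation, and its enamine is conjugated with a hindered ortho-substituted arene and is therefore a weaker nucleophile. The quinone methide from A10 has an unsubstituted methylene and two methoxy donors, which makes it short-lived towards oligomerisation and less electrophilic. Ring B of A8 again lacks the C5' oxygen, so a late oxidation is needed. The configurational lability of the α-aryl lactol is shared with the chosen route and does not discriminate.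
- Comparison: the chosen strategy uses a simple, stable 3-arylpropanal with an unconjugated enamine, and ring B arrives complete, bought as a symmetric quinone.

Key step: step 3

Remarks on the chemistry:
- Quinone 4 is taken to be purchasable.
- The sense of induction is assigned by the usual steric shielding model for diarylprolinol silyl ethers, under which the (R)-catalyst should give the (3S) lactol. If the opposite sense were found with this quinone, the (S)-catalyst would be used.

## Route

Step 1
Reactants: 1 3-(3,4-dimethoxyphenyl)propan-1-ol
Product: 2 3-(2-bromo-4,5-dimethoxyphenyl)propan-1-ol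
Conditions: NBS (1.05 equiv), MeCN, 0 °C to rt
Reagents that add atoms: N-bromosuccinimide, O=C1CCC(=O)N1Br
Why: Electrophilic aromatic bromination; the position para to one methoxy group and ortho to the side chain is the most activated and accessible site of a 4-alkylveratrole, and the primary alcohol is not oxidised under these conditions.

Step 2
Reactants: 2 3-(2-bromo-4,5-dimethoxyphenyl)propan-1-ol
Product: 3 3-(2-bromo-4,5-dimethoxyphenyl)propanal
Conditions: Dess–Martin periodinane (1.2 equiv), CH2Cl2, rt
Reagents that add atoms: none
Why: Dess–Martin oxidation of a primary alcohol stops at the aldehyde under neutral conditions; the aldehyde has no α-stereocentre and is used promptly.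

Step 3
Reactants: 3 3-(2-bromo-4,5-dimethoxyphenyl)propanal (1.5 equiv); 4 2,3-dimethoxy-1,4-benzoquinone
Product: 7 (3S)-3-[(2-bromo-4,5-dimethoxyphenyl)methyl]-6,7-dimethoxy-2,3-dihydro-1-benzofuran-2,5-diol (anomeric mixture at C2), via E-enamine 5 (not isolated), via open-chain hydroquinone aldehyde 6 (not isolated)
Conditions: (R)-2-{bis[3,5-bis(trifluoromethyl)phenyl][(trimethylsilyl)oxy]methyl}pyrrolidine (20 mol%), EtOH/H2O, −20 °C, Ar
Reagents that add atoms: none
Why: Condensation of 3 with the amine gives E-enamine 5, whose nucleophilic carbon (the future C3) adds in Michael fashion to an unsubstituted ring carbon of 4 (the future C1'). A proton shift aromatises the adduct to the hydroquinone, which makes the C–C bond formation irreversible, and hydrolysis of the iminium ion releases the catalyst and aldehyde 6. The hydroxyl ortho to the new bond then adds to the aldehyde carbon (5-exo-trig hemiacetalisation) and closes the five-membered lactol ring of 7, which keeps the α-aryl stereocentre out of the enol and enamine manifold. The closest known reaction type is the secondary-amine-catalysed enantioselective α-arylation of aldehydes with 1,4-quinones, which gives 3-substituted 2,3-dihydrobenzofuran-2-ols. The stereocentre is controlled by the catalyst: its bis(aryl)(silyloxy)methyl group blocks one face of the s-trans E-enamine, and with the (R)-catalyst the quinone should approach the open face that leads to 3S. The step needs enantiofacial selectivity, C-attack in preference to N- or O-attack, and suppression of redox between 4 and hydroquinone 6; the bulk of the amine, the low temperature and the excess of aldehyde are meant to secure these. No regiochemistry arises because a mirror plane makes the two free carbons of 4 equivalent, the methoxy-bearing carbons are deactivated as vinylogous ester positions, and the aryl bromide of 3 is inert.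

Step 4
Reactants: 7 (3S)-3-[(2-bromo-4,5-dimethoxyphenyl)methyl]-6,7-dimethoxy-2,3-dihydro-1-benzofuran-2,5-diol
Product: 8 (2S)-3-(2-bromo-4,5-dimethoxyphenyl)-2-(2,5-dihydroxy-3,4-dimethoxyphenyl)propan-1-ol
Conditions: NaBH4, MeOH/THF, 0 °C, Ar; aq. NH4Cl; crude product used at once
Reagents that add atoms: none
Why: Hydride reduction of a lactol: in the protic medium 7 is in ring–chain equilibrium with its hydroxy aldehyde tautomer (the open form numbered 6 in step 3), which NaBH4 should reduce faster than it enolises at 0 °C; once C2 is an alcohol, C3 is an ordinary benzylic centre. The hydroquinone is air-sensitive and is therefore not stored.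

Step 5
Reactants: 8 (2S)-3-(2-bromo-4,5-dimethoxyphenyl)-2-(2,5-dihydroxy-3,4-dimethoxyphenyl)propan-1-ol
Product: 9 (2S)-2-[2,5-bis(benzyloxy)-3,4-dimethoxyphenyl]-3-(2-bromo-4,5-dimethoxyphenyl)propan-1-ol
Conditions: BnBr (2.3 equiv), K2CO3, degassed DMF, rt, Ar
Reagents that add atoms: benzyl bromide, BrCc1ccccc1
Why: Williamson etherification; K2CO3 deprotonates only the two phenols, so the primary alcohol stays free for the ring closure, and exclusion of oxygen keeps the hydroquinone from oxidising before it is capped.

Step 6
Reactants: 9 (2S)-2-[2,5-bis(benzyloxy)-3,4-dimethoxyphenyl]-3-(2-bromo-4,5-dimethoxyphenyl)propan-1-ol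
Product: 10 (3S)-3-[2,5-bis(benzyloxy)-3,4-dimethoxyphenyl]-6,7-dimethoxy-3,4-dihydro-2H-chromene
Conditions: CuI (10 mol%), 3,4,7,8-tetramethyl-1,10-phenanthroline (20 mol%), Cs2CO3, toluene, 110 °C
Reagents that add atoms: none
Why: Intramolecular Ullmann-type C–O coupling of a primary alkoxide with an aryl bromide closes the six-membered ether O1–C8a; with both phenols capped the aliphatic oxygen is the only nucleophile, and C3 bears no acidifying group at this stage.

Step 7
Reactants: 10 (3S)-3-[2,5-bis(benzyloxy)-3,4-dimethoxyphenyl]-6,7-dimethoxy-3,4-dihydro-2H-chromene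
Product: 12 5-[(3S)-6,7-dimethoxy-3,4-dihydro-2H-chromen-3-yl]-2,3-dimethoxycyclohexa-2,5-diene-1,4-dione (the target), via hydroquinone 11 (not isolated)
Conditions: H2 (1 atm), Pd/C, EtOAc, rt; filter under Ar; then Ag2O, Et2O, rt, dark
Reagents that add atoms: none
Why: Hydrogenolysis of the two aryl benzyl ethers followed by oxidation of the free para-hydroquinone with Ag2O, a mild heterogeneous oxidant that does not attack ring A. No base is present, so the C3–H, which becomes vinylogously acidic in the quinone, should not be removed.

## Compound list

1 | 3-(3,4-dimethoxyphenyl)propan-1-ol | COc1ccc(CCCO)cc1OC | starting material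
2 | 3-(2-bromo-4,5-dimethoxyphenyl)propan-1-ol | COc1cc(Br)c(CCCO)cc1OC | intermediate
3 | 3-(2-bromo-4,5-dimethoxyphenyl)propanal | COc1cc(Br)c(CCC=O)cc1OC | intermediate
4 | 2,3-dimethoxy-1,4-benzoquinone | COC1=C(OC)C(=O)C=CC1=O | starting material
5 | (2R)-2-{bis[3,5-bis(trifluoromethyl)phenyl][(trimethylsilyl)oxy]methyl}-1-[(1E)-3-(2-bromo-4,5-dimethoxyphenyl)prop-1-en-1-yl]pyrrolidine | C[Si](C)(C)OC([C@H]1CCCN1/C=C/Cc1cc(OC)c(OC)cc1Br)(c1cc(cc(c1)C(F)(F)F)C(F)(F)F)c1cc(cc(c1)C(F)(F)F)C(F)(F)F | intermediate (not isolated)
6 | (2S)-3-(2-bromo-4,5-dimethoxyphenyl)-2-(2,5-dihydroxy-3,4-dimethoxyphenyl)propanal | O=C[C@@H](Cc1cc(OC)c(OC)cc1Br)c1cc(O)c(OC)c(OC)c1O | intermediate (not isolated)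
7 | (3S)-3-[(2-bromo-4,5-dimethoxyphenyl)methyl]-6,7-dimethoxy-2,3-dihydro-1-benzofuran-2,5-diol, anomeric mixture at C2 | OC1Oc2c(OC)c(OC)c(O)cc2[C@@H]1Cc1cc(OC)c(OC)cc1Br | intermediate
8 | (2S)-3-(2-bromo-4,5-dimethoxyphenyl)-2-(2,5-dihydroxy-3,4-dimethoxyphenyl)propan-1-ol | OC[C@@H](Cc1cc(OC)c(OC)cc1Br)c1cc(O)c(OC)c(OC)c1O | intermediate
9 | (2S)-2-[2,5-bis(benzyloxy)-3,4-dimethoxyphenyl]-3-(2-bromo-4,5-dimethoxyphenyl)propan-1-ol | OC[C@@H](Cc1cc(OC)c(OC)cc1Br)c1cc(OCc2ccccc2)c(OC)c(OC)c1OCc1ccccc1 | intermediate
10 | (3S)-3-[2,5-bis(benzyloxy)-3,4-dimethoxyphenyl]-6,7-dimethoxy-3,4-dihydro-2H-chromene | COc1c(OC)c(OCc2ccccc2)cc([C@H]2COc3cc(OC)c(OC)cc3C2)c1OCc1ccccc1 | intermediate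
11 | (3S)-3-(2,5-dihydroxy-3,4-dimethoxyphenyl)-6,7-dimethoxy-3,4-dihydro-2H-chromene | COc1c(OC)c(O)cc([C@H]2COc3cc(OC)c(OC)cc3C2)c1O | intermediate (not isolated)
12 | 5-[(3S)-6,7-dimethoxy-3,4-dihydro-2H-chromen-3-yl]-2,3-dimethoxycyclohexa-2,5-diene-1,4-dione | COC1=C(OC)C(=O)C([C@H]2COc3cc(OC)c(OC)cc3C2)=CC1=O | target

## Step count and risk

Total step count: 7. Longest linear sequence: 7 steps (1 to 12); quinone 4 enters at step 3 as purchased.

Least certain steps:

Step 3 (key step). The conjugate addition may be slow, because both carbonyls of 4 are attenuated by the vinylogous methoxy donors. Side processes could then take over: consumption of the amine catalyst by N-addition to the quinone or by displacement of a methoxy group, oxidation of the hydroquinone adduct by unreacted quinone, and erosion of enantiopurity through reversible opening of the lactol and renewed enamine formation.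

Fallback: set out from 3 and 4 and rejoin the route at 9, replacing steps 3 to 5. Quinone 4 is reduced with Na2S2O4 to 2,3-dimethoxybenzene-1,4-diol F1, which is benzylated (BnBr, K2CO3) to 1,4-bis(benzyloxy)-2,3-dimethoxybenzene F2. Reaction of F2 with (diacetoxyiodo)mesitylene and TfOH at low temperature gives [2,5-bis(benzyloxy)-3,4-dimethoxyphenyl](2,4,6-trimethylphenyl)iodonium trifluoromethanesulfonate F3. Aldehyde 3 is then α-arylated with F3 under CuBr and the trichloroacetate of the enantiomer of 5-benzyl-2-tert-butyl-3-methylimidazolidin-4-one that gives the S product, with NaHCO3. Here the enamine attacks an aryl–copper species of trivalent copper, and the mesityl group serves as the non-transferred ligand. The product is (2S)-2-[2,5-bis(benzyloxy)-3,4-dimethoxyphenyl]-3-(2-bromo-4,5-dimethoxyphenyl)propanal F4, which is reduced in the same flask with NaBH4 to 9. The arylating agent is no longer a quinone, so neither its low electrophilicity nor its redox chemistry matters, and the benzyl ethers are already in place.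

Step 6. Activation of the electron-rich, ortho-alkylated aryl bromide by the CuI catalyst may be sluggish, so that protodebromination or oxidation of the alkoxide to the aldehyde (which would also put C3 at risk) competes with ring closure.

Fallback: set out from 9 and rejoin at 10, closing O1–C2 instead of O1–C8a. Miyaura borylation (B2pin2, Pd(dppf)Cl2, KOAc, dioxane) gives (2S)-2-[2,5-bis(benzyloxy)-3,4-dimethoxyphenyl]-3-[4,5-dimethoxy-2-(4,4,5,5-tetramethyl-1,3,2-dioxaborolan-2-yl)phenyl]propan-1-ol F5. Oxidation with NaBO3 gives 2-{(2S)-2-[2,5-bis(benzyloxy)-3,4-dimethoxyphenyl]-3-hydroxypropyl}-4,5-dimethoxyphenol F6. Mitsunobu closure (PPh3, DIAD, THF) of the ring A phenol onto the primary alcohol gives 10.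

Step 5. The free hydroquinone may be oxidised by traces of air under K2CO3. The resulting quinone can be attacked at C6' by its own primary alcohol and can lose configuration at C3. Alkylation of the hindered C2' hydroxyl may also stall.

Fallback: set out from 8 and rejoin at 9. Crude 8 is peracetylated (Ac2O, pyridine) to (2S)-3-(2-bromo-4,5-dimethoxyphenyl)-2-[2,5-bis(acetyloxy)-3,4-dimethoxyphenyl]propyl acetate F7, which is air-stable and can be purified. F7 is then treated with K2CO3 and BnBr in degassed MeOH/DMF. Methanolysis releases each phenoxide in the presence of the alkylating agent, so it is benzylated as it forms, and the primary acetate is cleaved to the free alcohol, giving 9.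

## Further compounds

F1 | step 3 | 2,3-dimethoxybenzene-1,4-diol | COc1c(O)ccc(O)c1OC
F2 | step 3 | 1,4-bis(benzyloxy)-2,3-dimethoxybenzene | COc1c(OCc2ccccc2)ccc(OCc2ccccc2)c1OC
F3 | step 3 | [2,5-bis(benzyloxy)-3,4-dimethoxyphenyl](2,4,6-trimethylphenyl)iodonium trifluoromethanesulfonate | COc1c(OC)c(OCc2ccccc2)cc([I+]c2c(C)cc(C)cc2C)c1OCc1ccccc1.[O-]S(=O)(=O)C(F)(F)F
F4 | step 3 | (2S)-2-[2,5-bis(benzyloxy)-3,4-dimethoxyphenyl]-3-(2-bromo-4,5-dimethoxyphenyl)propanal | O=C[C@@H](Cc1cc(OC)c(OC)cc1Br)c1cc(OCc2ccccc2)c(OC)c(OC)c1OCc1ccccc1
F5 | step 6 | (2S)-2-[2,5-bis(benzyloxy)-3,4-dimethoxyphenyl]-3-[4,5-dimethoxy-2-(4,4,5,5-tetramethyl-1,3,2-dioxaborolan-2-yl)phenyl]propan-1-ol | OC[C@@H](Cc1cc(OC)c(OC)cc1B1OC(C)(C)C(C)(C)O1)c1cc(OCc2ccccc2)c(OC)c(OC)c1OCc1ccccc1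
F6 | step 6 | 2-{(2S)-2-[2,5-bis(benzyloxy)-3,4-dimethoxyphenyl]-3-hydroxypropyl}-4,5-dimethoxyphenol | OC[C@@H](Cc1cc(OC)c(OC)cc1O)c1cc(OCc2ccccc2)c(OC)c(OC)c1OCc1ccccc1
F7 | step 5 | (2S)-3-(2-bromo-4,5-dimethoxyphenyl)-2-[2,5-bis(acetyloxy)-3,4-dimethoxyphenyl]propyl acetate | CC(=O)OC[C@@H](Cc1cc(OC)c(OC)cc1Br)c1cc(OC(C)=O)c(OC)c(OC)c1OC(C)=O
A1 | alternative 1 | (3S)-3-[3-(benzyloxy)-4,5-dimethoxyphenyl]-6,7-dimethoxychroman | COc1cc([C@H]2COc3cc(OC)c(OC)cc3C2)cc(OCc2ccccc2)c1OC
A2 | alternative 1 | 4-iodo-1,2-dimethoxybenzene | COc1ccc(I)cc1OC
A3 | alternative 1 | (2S)-2-[3-(benzyloxy)-4,5-dimethoxyphenyl]-3-bromopropan-1-ol | OC[C@@H](CBr)c1cc(OC)c(OC)c(OCc2ccccc2)c1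
A4 | alternative 2 | 2-{(1S)-2-[2-(benzyloxy)-4,5-dimethoxyphenyl]-1-[3,4-dimethoxy-2-(methoxymethoxy)phenyl]ethyl}-4,4,5,5-tetramethyl-1,3,2-dioxaborolane | COCOc1c([C@H](Cc2cc(OC)c(OC)cc2OCc2ccccc2)B2OC(C)(C)C(C)(C)O2)ccc(OC)c1OC
A5 | alternative 2 | vinylboronic acid pinacol ester | C=CB1OC(C)(C)C(C)(C)O1
A6 | alternative 2 | 2-(benzyloxy)-4,5-dimethoxyphenyl trifluoromethanesulfonate | COc1cc(OCc2ccccc2)c(OS(=O)(=O)C(F)(F)F)cc1OC
A7 | alternative 2 | [3,4-dimethoxy-2-(methoxymethoxy)phenyl]lithium | [Li]c1ccc(OC)c(OC)c1OCOC
A8 | alternative 3 | (3S)-3-[2-(benzyloxy)-3,4-dimethoxyphenyl]-6,7-dimethoxychroman-2-ol, anomeric mixture at C2 | COc1ccc([C@H]2C(O)Oc3cc(OC)c(OC)cc3C2)c(OCc2ccccc2)c1OC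
A9 | alternative 3 | 2-[2-(benzyloxy)-3,4-dimethoxyphenyl]acetaldehyde | COc1ccc(CC=O)c(OCc2ccccc2)c1OC
A10 | alternative 3 | 4,5-dimethoxy-2-[(4-methylbenzenesulfonyl)methyl]phenol | COc1cc(O)c(CS(=O)(=O)c2ccc(C)cc2)cc1OC
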